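The numbers in the tables were generated by integration from invented constants; scatter was added.

Saturday's flask has a leftover: from 10.0 min to 40.0 min the readings stand near 29.6% of the Q charged, so about 70.3% of the Q stays unturned. You must say whether Z has stopped working or the way back has caught up.

| setting | Saturday's | Monday's | flask |
|---|---|---|---|
| Q | 0.10 M | 0.10 M | 0.10 M |
| G | 0.30 M | 0.60 M | 0.300 M |
| Z | 0.50 mM | 0.50 mM | 0.50 mM |
| remark | the very flask that is asked about, followed so far | run made earlier |  |
| time |  |  | 1.0 h |

| Saturday's: time / min | Saturday's: X / % | Monday's: time / min | Monday's: X / % |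
|---|---|---|---|
| 10.0 | 29.1 | 0.417 | 12.6 |
| 20.0 | 30.0 | 1.00 | 25.5 |
| 25.0 | 29.1 | 2.00 | 35.3 |
| 40.0 | 30.4 | 3.00 | 40.8 |

(scatter of a reading: 0.5 percentage points)

- removed X is counted in
- steps thought possible: Z -> J; Q + G + Z <-> Z + X
- additions bring no volume worth counting

- ochre: at 1.0 h add Z, 100% of the amount charged, then wait 1.0 h
- red: at 1.0 h take out 90% of the X then present, then wait 1.0 h
- blue: change nothing and wait 1.0 h more
- grey: at 1.0 h add G, 50.0% of the amount charged, then wait 1.0 h

* X, in percent of the Q first charged, at 1.0 h
* the remedy with the largest gain of X, or "none" below 2 percentage points (ochre / red / blue / grey / none)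
* X present, with what was taken out counted in, in percent of the Q first charged, after ochre
* X present, with what was taken out counted in, in percent of the Q first charged, after red

Saturday's readings give 1.56 L mol⁻¹ for the stopping quotient, the reaction quotient X/(Q·G) taken where a flask stands still. Both directions of the catalysed step run through Z, so a flask charged without X climbs towards the equilibrium constant and stops below it if Z has turned into J first. The quotient is therefore a floor for that constant, not the constant itself. Monday's last reading gives 1.23 L mol⁻¹, lower than Saturday's and still climbing, so it goes against neither case. I commit to a reading near 29.6% at the hour, and I hold the floor open: if Z has stopped working, red gains nothing and ochre gains.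

The forecast reads 29.8%, picks red, and gives 30% after ochre and 47% after red, its ground being “Taking equilibrium with live Z”. Where I keep a floor, it keeps a constant.

The flask gives 30.2% at the hour. The remedy is ochre, which gains 5.7 percentage points and reaches 35.9%. Red ends at 30.2%, a gain of 0 points, and blue and grey each gain 0 points.

    Z → J (k = 0.00508 s⁻¹)
    Q + G + Z ⇌ Z + X (K = 2.27 L mol⁻¹, k = 21.4 L² mol⁻² s⁻¹)

At 60.0 min Saturday's flask holds Z 0% and J 100%, and its stopping quotient, 1.60 L mol⁻¹, is 70.5% of the constant 2.27 L mol⁻¹. Now take a neighbouring flask, the same but with G raised to 0.75 M. Its X of 56.0% and Q of 44.0% give a stopping quotient of 1.84 L mol⁻¹, again below the constant, with Z at 0% after 60.0 min.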